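Amber is the flask to watch: its ring is built at 60 °C, and then the flask is heated to 110 °C for the last hours of the run.

| flask | solid substrate | temperature | remark | time |
|---|---|---|---|---|
| alpha | 2.7 M | 72 °C | run made earlier |  |
| delta | 2.7 M | 100 °C | run made earlier |  |
| amber | 1.9 M |  | at 60 °C until 20 h, from then on at 110 °C | 25 h |
| violet | 1.9 M | 60 °C |  | 25 h |
| red | 1.9 M | 110 °C |  | 25 h |
| blue | 1.9 M | 85 °C |  | 25 h |

| run | time / h | ring / % |
|---|---|---|
| alpha | 1.33 | 0.3 |
| alpha | 2.00 | 2.2 |
| alpha | 3.00 | 3.0 |
| alpha | 6.00 | 6.0 |
| alpha | 12.0 | 13.3 |
| alpha | 15.0 | 15.8 |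
| delta | 0.333 | 1.0 |
| delta | 0.500 | 0.8 |
| delta | 0.833 | 0 |
| delta | 1.33 | 0.2 |
| delta | 3.00 | 2.2 |
| delta | 4.00 | 0.6 |

(readings scatter by 1 percentage point)

- the best flask by amount of ring, in percent of the solid substrate charged; "all alike" if 1.5 percentage points covers them all (amber / violet / red / blue / all alike)
- amount of ring at the end, in percent of the solid substrate charged, amber
- amount of ring at the end, in percent of the solid substrate charged, violet
- amount of ring at the end, in percent of the solid substrate charged, red
- amount of ring at the end, in percent of the solid substrate charged, blue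

I kept the books for amber on its 1.9 M of solid substrate, the limiting reagent. The first entry is ring made cold. The alpha run climbed from 3.0 % to 15.8 % between 3.00 h and 15.0 h, which on its charge is 0.0288 M h⁻¹. Carried over as a molar pace, that books 30.3 % of amber's charge by the change, and I expected less, since 60 °C is colder than 72 °C.

The second entry is ring after the change. The delta run already read 1.0 % at 0.333 h, and its readings average 0.800 %, so within their scatter I read ring's lifetime in the delta run as no longer than that first time. Amber's hot hours divided by it give at least 15.0. This hot count, hot hours over ring's hot lifetime, told me the cold entry would not stay. I rewrote it to delta's molar level, 1.14 % of amber's charge, assuming 110 °C behaves like 100 °C. The books close with the other 98.9 % in solid substrate, starting material and open dimer, which no reading splits.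

The forecast named violet as best, with 1.5 % for amber, 14 % for violet, 0.7 % for red and 6 % for blue. For amber it held that “the ring should then revert and drain to dimer”.

The flasks gave 1.08 % in amber, 28.1 % in violet, 1.01 % in red and 14.4 % in blue, with violet the best. Amber held 21.1 % ring after 20.0 h, yet it ended 0.07 percentage points from red.

    starting material ⇌ ring (K = 5.90, k = 0.0675 h⁻¹, Ea = 120 kJ mol⁻¹, ΔH = −86.0 kJ mol⁻¹)
    2 starting material → open dimer (k = 0.0114 L mol⁻¹ h⁻¹, Ea = 90.0 kJ mol⁻¹)
    crystals ⇌ ring, rate k3*(cs3 - [ring]) while solid is left; crystals form when [ring] > cs3 (solubility = 0.780 M, k = 5.20 h⁻¹)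
    solid substrate ⇌ starting material, rate k4*(cs4 - [starting material]) while solid is left; crystals form when [starting material] > cs4 (solubility = 1.00 M, k = 0.0679 h⁻¹)
    (constants at 60 °C)

Amber left until 4.0 d spends 76.0 h hot, a hot count of at least 228. That flask ended below my hot level, though ring over starting material stood at 0.102, as in amber at 25.0 h with 0.103. Its books closed with solid substrate at 0 %, crystals at 0 %, starting material at 0.600 %, ring at 0.0615 % and open dimer at 99.3 %.

(The runs are calculated with made-up constants; noise was put on by code.)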